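**Strategy.** The target is a 2,4-cis (2S,4S)-7,4'-dihydroxyflavan bonded through C4 to C8 of (−)-epicatechin. Its ring C is cut at O1–C2 and C4a–C4: ring A then is resorcinol, a C,O-bis-nucleophile (C4a para to the 7-OH, next to the phenol oxygen O1), and C2–C3–C4 is an enone whose β-carbon C4 carries C8 of perbenzylated epicatechin (ring D) and whose carbonyl carbon C2 carries ring B. A chiral Brønsted acid should merge the two by Friedel–Crafts conjugate addition and cyclodehydration into a 4-aryl-4H-chromene with C4 set; the electron-rich ring D stabilises the cation at C4. A final hydrogenation sets C2 cis and removes all benzyl groups.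

Key step: step 5

Remark: the sense of induction of the chiral acid in step 5 cannot be predicted with confidence for this enone; the (R)-acid is written, and the antipode that gives 4S would be fixed by a short screen.

**Step 1**
Reactants: 1 (−)-epicatechin
Product: 2 5,7,3',4'-tetra-O-benzyl-(−)-epicatechin
Conditions: BnBr (4.4 equiv), K2CO3, DMF, 0 °C to rt, argon
Reagents that add atoms: benzyl bromide BrCc1ccccc1
Why: Williamson etherification in which K2CO3 deprotonates only the four phenols, so the secondary 3-OH should stay free and the mild base under argon should leave C2 and C3 untouched.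

**Step 2**
Reactants: 2 5,7,3',4'-tetra-O-benzyl-(−)-epicatechin
Product: 3 3,5,7,3',4'-penta-O-benzyl-(−)-epicatechin
Conditions: NaH, BnBr, n-Bu4NI (cat.), DMF, 0 °C to rt
Reagents that add atoms: benzyl bromide BrCc1ccccc1
Why: Williamson etherification of the secondary alkoxide, safe for C2 because no free phenol is left to open ring F through a quinone methide, and it removes the last free hydroxyl before the Vilsmeier and acid steps.

**Step 3**
Reactants: 3 3,5,7,3',4'-penta-O-benzyl-(−)-epicatechin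
Product: 5 penta-O-benzylepicatechin-8-carbaldehyde, via aryl iminium salt 4 (not isolated)
Conditions: POCl3, DMF, 0 °C to 50 °C; then aq. NaOH, 0 °C to rt
Reagents that add atoms: N,N-dimethylformamide CN(C)C=O; water O
Why: Vilsmeier–Haack formylation of the phloroglucinol-type ring D, expected at C8 (between the 7-OBn group and the tied-back ring oxygen) and not at C6 (between two OBn groups), the same preference that bromination of such ethers shows, while the catechol ring E is far less activated.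

**Step 4**
Reactants: 5 penta-O-benzylepicatechin-8-carbaldehyde; 6 4'-(benzyloxy)acetophenone
Product: 8 (E)-1-[4-(benzyloxy)phenyl]-3-(penta-O-benzylepicatechin-8-yl)prop-2-en-1-one, via aldol adduct 7 (not isolated)
Conditions: KOH (aq.), EtOH/THF, rt
Reagents that add atoms: none
Why: Claisen–Schmidt condensation in which the non-enolisable aldehyde takes up the acetophenone enolate and E1cB loss of water should give the conjugated (E)-enone, the perbenzylated epicatechin having no base-labile centre.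

**Step 5**
Reactants: 8 (E)-1-[4-(benzyloxy)phenyl]-3-(penta-O-benzylepicatechin-8-yl)prop-2-en-1-one; 9 resorcinol
Product: 12 (4S)-2-[4-(benzyloxy)phenyl]-4-(penta-O-benzylepicatechin-8-yl)-4H-chromen-7-ol, via keto-phenol adduct 10 (not isolated), via hemiketal 11 (not isolated)
Conditions: (R)-3,3'-bis(2,4,6-triisopropylphenyl)-1,1'-binaphthyl-2,2'-diyl N-triflylphosphoramide (10 mol %), resorcinol (5 equiv), 4 Å MS, CH2Cl2/toluene, −20 °C to rt, then 40 °C, argon
Reagents that add atoms: none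
Why: The N-triflylphosphoramide protonates the vinylogous-ester-like carbonyl of 8 to a hydroxyallyl cation stabilised by the trioxygenated ring D, while its phosphoryl oxygen hydrogen-bonds a resorcinol OH, so that resorcinol C4 (ortho to that OH, para to the other) adds to the β-carbon to give 10 (C4a–C4), whose phenol then adds to the ketone to give 11 (O1–C2), which loses water to 12. The closest known reaction type is the acid-catalysed condensation of resorcinols and naphthols with chalcones to 2,4-diaryl-4H-chromenes, run here with a chiral Brønsted acid as in enantioselective Friedel–Crafts additions of hydroxyarenes and indoles to enones. Ring C closes by 6-exo-trig attack of the phenol oxygen on the carbonyl carbon, followed by E1 dehydration of the hemiketal. The C4 stereocentre (S) should be set by the catalyst, which shields one face of the ion-paired cation; the remote epicatechin centres are expected to exert little bias. The step needs site selectivity (β-carbon as C4 and carbonyl carbon as C2, fixed by the enone polarity; resorcinol C4 over C2, secured by sterics and the para-OH), mono-annulation (excess resorcinol) and closure on the resorcinol oxygen only, secured by benzylation of every epicatechin hydroxyl.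

**Step 6**
Reactants: 12 (4S)-2-[4-(benzyloxy)phenyl]-4-(penta-O-benzylepicatechin-8-yl)-4H-chromen-7-ol
Product: 13 the target (2R,3R)-2-(3,4-dihydroxyphenyl)-8-[(2S,4S)-7-hydroxy-2-(4-hydroxyphenyl)chroman-4-yl]chromane-3,5,7-triol
Conditions: H2 (4 bar), Pd(OH)2/C, THF/MeOH, rt
Reagents that add atoms: none
Why: Heterogeneous hydrogenation should add H2 syn to the enol-ether C2=C3 bond from the face opposite the bulky pseudo-axial C4 aryl group, which places the C2 aryl cis to it (2S), while hydrogenolysis cleaves the six benzyl ethers in the same operation.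

**Compound list**

1 | (−)-epicatechin, (2R,3R)-2-(3,4-dihydroxyphenyl)chromane-3,5,7-triol | Oc1cc(O)c2c(c1)O[C@H](c1ccc(O)c(O)c1)[C@H](O)C2 | starting material

2 | (2R,3R)-5,7-bis(benzyloxy)-2-[3,4-bis(benzyloxy)phenyl]chroman-3-ol (5,7,3',4'-tetra-O-benzyl-(−)-epicatechin) | c1ccccc1COc1cc(OCc3ccccc3)c2c(c1)O[C@H](c1ccc(OCc3ccccc3)c(OCc3ccccc3)c1)[C@H](O)C2 | intermediate

3 | (2R,3R)-3,5,7-tris(benzyloxy)-2-[3,4-bis(benzyloxy)phenyl]chroman (penta-O-benzyl-(−)-epicatechin) | c1ccccc1COc1cc(OCc3ccccc3)c2c(c1)O[C@H](c1ccc(OCc3ccccc3)c(OCc3ccccc3)c1)[C@H](OCc1ccccc1)C2 | intermediate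

4 | N-{[(2R,3R)-3,5,7-tris(benzyloxy)-2-[3,4-bis(benzyloxy)phenyl]chroman-8-yl]methylidene}-N-methylmethanaminium dichlorophosphate | c1ccccc1COc1cc(OCc3ccccc3)c2c(c1C=[N+](C)C)O[C@H](c1ccc(OCc3ccccc3)c(OCc3ccccc3)c1)[C@H](OCc1ccccc1)C2.[O-]P(Cl)(Cl)=O | intermediate

5 | (2R,3R)-3,5,7-tris(benzyloxy)-2-[3,4-bis(benzyloxy)phenyl]chroman-8-carbaldehyde | c1ccccc1COc1cc(OCc3ccccc3)c2c(c1C=O)O[C@H](c1ccc(OCc3ccccc3)c(OCc3ccccc3)c1)[C@H](OCc1ccccc1)C2 | intermediate

6 | 4'-(benzyloxy)acetophenone, 1-[4-(benzyloxy)phenyl]ethan-1-one | CC(=O)c1ccc(OCc2ccccc2)cc1 | starting material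

7 | 1-[4-(benzyloxy)phenyl]-3-hydroxy-3-[(2R,3R)-3,5,7-tris(benzyloxy)-2-[3,4-bis(benzyloxy)phenyl]chroman-8-yl]propan-1-one (both carbinol epimers) | O=C(CC(O)c1c(OCc2ccccc2)cc(OCc2ccccc2)c2c1O[C@H](c1ccc(OCc3ccccc3)c(OCc3ccccc3)c1)[C@H](OCc1ccccc1)C2)c1ccc(OCc2ccccc2)cc1 | intermediate

8 | (E)-1-[4-(benzyloxy)phenyl]-3-[(2R,3R)-3,5,7-tris(benzyloxy)-2-[3,4-bis(benzyloxy)phenyl]chroman-8-yl]prop-2-en-1-one | O=C(/C=C/c1c(OCc2ccccc2)cc(OCc2ccccc2)c2c1O[C@H](c1ccc(OCc3ccccc3)c(OCc3ccccc3)c1)[C@H](OCc1ccccc1)C2)c1ccc(OCc2ccccc2)cc1 | intermediate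

9 | resorcinol, benzene-1,3-diol | Oc1cccc(O)c1 | starting material

10 | (3S)-1-[4-(benzyloxy)phenyl]-3-(2,4-dihydroxyphenyl)-3-[(2R,3R)-3,5,7-tris(benzyloxy)-2-[3,4-bis(benzyloxy)phenyl]chroman-8-yl]propan-1-one | O=C(C[C@H](c1c(OCc2ccccc2)cc(OCc2ccccc2)c2c1O[C@H](c1ccc(OCc3ccccc3)c(OCc3ccccc3)c1)[C@H](OCc1ccccc1)C2)c1ccc(O)cc1O)c1ccc(OCc2ccccc2)cc1 | intermediate

11 | (4S)-2-[4-(benzyloxy)phenyl]-4-[(2R,3R)-3,5,7-tris(benzyloxy)-2-[3,4-bis(benzyloxy)phenyl]chroman-8-yl]chromane-2,7-diol (both C2 epimers) | OC1(c2ccc(OCc3ccccc3)cc2)C[C@H](c2c(OCc3ccccc3)cc(OCc3ccccc3)c3c2O[C@H](c2ccc(OCc4ccccc4)c(OCc4ccccc4)c2)[C@H](OCc2ccccc2)C3)c2ccc(O)cc2O1 | intermediate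

12 | (4S)-2-[4-(benzyloxy)phenyl]-4-[(2R,3R)-3,5,7-tris(benzyloxy)-2-[3,4-bis(benzyloxy)phenyl]chroman-8-yl]-4H-chromen-7-ol | C1(c2ccc(OCc3ccccc3)cc2)=C[C@H](c2c(OCc3ccccc3)cc(OCc3ccccc3)c3c2O[C@H](c2ccc(OCc4ccccc4)c(OCc4ccccc4)c2)[C@H](OCc2ccccc2)C3)c2ccc(O)cc2O1 | intermediate

13 | (2R,3R)-2-(3,4-dihydroxyphenyl)-8-[(2S,4S)-7-hydroxy-2-(4-hydroxyphenyl)chroman-4-yl]chromane-3,5,7-triol | Oc1ccc([C@@H]2C[C@H](c3c(O)cc(O)c4c3O[C@H](c3ccc(O)c(O)c3)[C@H](O)C4)c3ccc(O)cc3O2)cc1 | target

**Totals.** Total step count: 6. Longest linear sequence: 6 steps (1 to 13).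

**Steps most likely to fail**

1. Step 5. The catalyst may give weak facial control at C4, reversible Friedel–Crafts addition at 40 °C may erode the C4 configuration, and resorcinol may be alkylated twice. Fallback, setting out from 8: C4 would be set by a Hayashi–Miyaura addition. Commercial 4-bromoresorcinol would be protected (NaH, MOMCl, THF, 0 °C) to 1-bromo-2,4-bis(methoxymethoxy)benzene F1. Miyaura borylation (B2pin2, PdCl2(dppf), KOAc, dioxane, 90 °C) would give 2-[2,4-bis(methoxymethoxy)phenyl]-4,4,5,5-tetramethyl-1,3,2-dioxaborolane F2. Its addition to 8 ([Rh(OH)(cod)]2, BINAP antipode chosen for 4S, KOH, dioxane/H2O, 60 °C) should give (3S)-1-[4-(benzyloxy)phenyl]-3-[2,4-bis(methoxymethoxy)phenyl]-3-(penta-O-benzylepicatechin-8-yl)propan-1-one F3. Acid (TsOH, MeOH/CH2Cl2, 40 °C; then toluene, 4 Å MS, 60 °C) would remove both MOM groups and cyclodehydrate the keto-phenol, coming back to the route at 12.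

2. Step 6. Saturation of the hindered enol ether may be slow or may lose facial selectivity once the phenols are free, and the benzylic C2–O1 bond may be hydrogenolysed on long exposure. Fallback, setting out from 12: ionic hydrogenation (Et3SiH, CF3CO2H, CH2Cl2, −40 °C to 0 °C) would protonate C3 and deliver hydride axially to the 2-aryl oxocarbenium ion, giving (2S,4S)-2-[4-(benzyloxy)phenyl]-4-(penta-O-benzylepicatechin-8-yl)chroman-7-ol F4 with the cis arrangement fixed before any phenol is freed. Plain hydrogenolysis (H2 1 bar, Pd(OH)2/C, THF/MeOH, rt) would then come back to the route at 13.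

3. Step 3. Formylation may partly occur at C6, or conversion of the hindered arene may stall. Fallback, setting out from 3: bromination (NBS, CH2Cl2, −78 °C to rt), whose C8 preference is established for such benzyl ethers, would give 8-bromo-penta-O-benzylepicatechin F5. Bromine–lithium exchange (n-BuLi, THF, −78 °C) would give 8-lithio-penta-O-benzylepicatechin F6, and a DMF quench with aq. NH4Cl work-up would come back to the route at 5.

**Further compounds**

F1 | step 5 | 1-bromo-2,4-bis(methoxymethoxy)benzene | COCOc1ccc(Br)c(OCOC)c1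
F2 | step 5 | 2-[2,4-bis(methoxymethoxy)phenyl]-4,4,5,5-tetramethyl-1,3,2-dioxaborolane | COCOc1ccc(B2OC(C)(C)C(C)(C)O2)c(OCOC)c1
F3 | step 5 | (3S)-1-[4-(benzyloxy)phenyl]-3-[2,4-bis(methoxymethoxy)phenyl]-3-[(2R,3R)-3,5,7-tris(benzyloxy)-2-[3,4-bis(benzyloxy)phenyl]chroman-8-yl]propan-1-one | O=C(C[C@H](c1c(OCc2ccccc2)cc(OCc2ccccc2)c2c1O[C@H](c1ccc(OCc3ccccc3)c(OCc3ccccc3)c1)[C@H](OCc1ccccc1)C2)c1ccc(OCOC)cc1OCOC)c1ccc(OCc2ccccc2)cc1
F4 | step 6 | (2S,4S)-2-[4-(benzyloxy)phenyl]-4-[(2R,3R)-3,5,7-tris(benzyloxy)-2-[3,4-bis(benzyloxy)phenyl]chroman-8-yl]chroman-7-ol | C(c1ccccc1)Oc1ccc([C@@H]2C[C@H](c3c(OCc4ccccc4)cc(OCc4ccccc4)c4c3O[C@H](c3ccc(OCc5ccccc5)c(OCc5ccccc5)c3)[C@H](OCc3ccccc3)C4)c3ccc(O)cc3O2)cc1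
F5 | step 3 | (2R,3R)-3,5,7-tris(benzyloxy)-2-[3,4-bis(benzyloxy)phenyl]-8-bromochroman | c1ccccc1COc1cc(OCc3ccccc3)c2c(c1Br)O[C@H](c1ccc(OCc3ccccc3)c(OCc3ccccc3)c1)[C@H](OCc1ccccc1)C2
F6 | step 3 | [(2R,3R)-3,5,7-tris(benzyloxy)-2-[3,4-bis(benzyloxy)phenyl]chroman-8-yl]lithium | c1ccccc1COc1cc(OCc3ccccc3)c2c(c1[Li])O[C@H](c1ccc(OCc3ccccc3)c(OCc3ccccc3)c1)[C@H](OCc1ccccc1)C2
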